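**Retrosynthetic overview**
- Avoided: the usual C3–C1′ Suzuki coupling of a 3-iodochromone with a pre-prenylated arylboron reagent, followed by SeO2 oxidation. Here the bare isoflavone core is made first and edited last, with no protecting groups.
- Side-chain C=C disconnection (key step): Vogelin E ⇐ (E)-enal ⇐ cross-metathesis of fully unprotected 3′-allylgenistein with methacrolein. This sets the E-alkene.
- C3′–C bond: aromatic Claisen O→C relay from 4′-O-allylgenistein. That ether comes from dianion-controlled 4′-O-allylation of free genistein, which overrides the higher innate reactivity of ring A.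
- Core: genistein ⇐ one-carbon (C-2) insertion from DMF into the deoxybenzoin ⇐ Friedel–Crafts acylation of phloroglucinol with 4-hydroxyphenylacetic acid.
- Ring order: rings A and B are purchased arenes. Ring C (the 4-pyranone) is the only ring formed (Step 2), before any side-chain work.

Assumption: the target has no stereocentre and is achiral, so "single enantiomer" is read as the single (E)-alkene isomer encoded in the SMILES (CH2OH trans to CH2Ar).

**Step 1**
Reactants: 1 phloroglucinol (anhydrous); 2 4-hydroxyphenylacetic acid
Product: 3 2-(4-hydroxyphenyl)-1-(2,4,6-trihydroxyphenyl)ethan-1-one (the deoxybenzoin)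
Conditions: BF3·OEt2 (neat), 80 °C, 2 h; aq. NaOAc
Reagents that add atoms: none (all product atoms come from 1 and 2; H2O is lost)
Why: Friedel–Crafts C-acylation, in which BF3 activates the acid, symmetric electron-rich phloroglucinol is acylated at any of three equivalent carbons, and the resulting BF2-chelated aryl ketone is deactivated toward a second acylation; no stereo-element is formed.

**Step 2**
Reactants: 3 deoxybenzoin; 4 N,N-dimethylformamide (C1 source and solvent)
Product: 5 genistein (5,7-dihydroxy-3-(4-hydroxyphenyl)-4H-chromen-4-one)
Conditions: BF3·OEt2, MsCl, DMF, 50 → 80 °C, 2 h; H2O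
Reagents that add atoms: DMF, CN(C)C=O (supplies C-2–H)
Why: Vilsmeier-type formylation–cyclocondensation (classical deoxybenzoin-to-isoflavone closure), in which the DMF/MsCl iminium salt attacks the benzylic carbon of the BF2-chelated enol and one of the two equivalent ortho-OH groups closes ring C with loss of Me2NH, the free phenols being regenerated on aqueous work-up.

**Step 3**
Reactants: 5 genistein; 6 allyl bromide
Product: 7 4′-O-allylgenistein (5,7-dihydroxy-3-[4-(prop-2-enyloxy)phenyl]-4H-chromen-4-one)
Conditions: t-BuOK (2.05 equiv), DMF, 0 °C, 30 min; then 6 (1.0 equiv), 0 °C → rt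
Reagents that add atoms: allyl bromide, C=CCBr
Why: Williamson etherification under dianion control, in which two equivalents of base ionise 7-OH (pKa ≈ 7) and 4′-OH (pKa ≈ 10) but not the chelated 5-OH (pKa ≈ 13), and the last-formed 4′-phenoxide, unlike the vinylogous-carboxylate 7-phenoxide, is the far better nucleophile and takes the single equivalent of electrophile.

**Step 4**
Reactants: 7 4′-O-allylgenistein
Product: 8 3′-allylgenistein (5,7-dihydroxy-3-[4-hydroxy-3-(prop-2-enyl)phenyl]-4H-chromen-4-one)
Conditions: PhNEt2, 210 °C, Ar, 4 h (sealed tube or microwave)
Reagents that add atoms: none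
Why: Aromatic Claisen rearrangement ([3,3] shift then tautomerisation), in which the O-tether forces C–C bond formation on ring B although ring A is the more nucleophilic arene, C-3′ and C-5′ are equivalent so one regioisomer forms, the isoflavone is thermally robust, and the weakly basic non-nucleophilic solvent suppresses acid-catalysed closure to the 2-methyldihydrobenzofuran.

**Step 5 (key step)**
Reactants: 8 3′-allylgenistein; 9 methacrolein (freshly distilled)
Product: 10 (E)-4-[5-(5,7-dihydroxy-4-oxo-4H-chromen-3-yl)-2-hydroxyphenyl]-2-methylbut-2-enal (CHO trans to CH2Ar)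
Conditions: 9 (10 equiv), Hoveyda–Grubbs II (5 mol %), 2,6-dichloro-1,4-benzoquinone (10 mol %), degassed EtOAc, 60 °C, 12 h
Reagents that add atoms: methacrolein, C=C(C)C=O (ethylene is lost)
Why: Olefin cross-metathesis of a type I terminal alkene with excess non-dimerising electron-poor 1,1-disubstituted alkene, in which Ru carbenes tolerate free phenols, the hindered electron-poor chromone C2=C3 bond is inert, any homodimer of 8 re-enters by secondary metathesis, the quinone quenches Ru–H allyl-to-propenyl isomerisation, and the 2-methyl-2-enal forms essentially only as the E isomer (>20:1), which sets the sole stereo-element.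

**Step 6**
Reactants: 10 (E)-enal
Product: 11 Vogelin E (5,7-dihydroxy-3-{4-hydroxy-3-[(E)-4-hydroxy-3-methylbut-2-enyl]phenyl}-4H-chromen-4-one)
Conditions: NaBH4 (1.5 equiv), CeCl3·7H2O (1.2 equiv), MeOH/THF 1:1, −40 → −20 °C, 30 min; sat. NH4Cl (keep pH ≈ 6–7)
Reagents that add atoms: none (hydride and proton only)
Why: Luche 1,2-reduction, in which the aldehyde is reduced within minutes at low temperature while the chromone carbonyl (a 5-OH-chelated vinylogous ester) is untouched, the alkene is not involved so the E geometry is retained, and the near-neutral quench avoids ionisation or cyclisation of the o-hydroxyaryl allylic alcohol.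

**Compound list**
1 | phloroglucinol (benzene-1,3,5-triol) | Oc1cc(O)cc(O)c1 | starting material
2 | 4-hydroxyphenylacetic acid | OC(=O)Cc1ccc(O)cc1 | starting material
3 | 2-(4-hydroxyphenyl)-1-(2,4,6-trihydroxyphenyl)ethan-1-one | O=C(Cc1ccc(O)cc1)c1c(O)cc(O)cc1O | intermediate
4 | N,N-dimethylformamide | CN(C)C=O | starting material (C1 source)
5 | genistein | O=c1c(-c2ccc(O)cc2)coc2cc(O)cc(O)c12 | intermediate
6 | allyl bromide | C=CCBr | starting material
7 | 4′-O-allylgenistein | C=CCOc1ccc(-c2coc3cc(O)cc(O)c3c2=O)cc1 | intermediate
8 | 3′-allylgenistein | C=CCc1cc(-c2coc3cc(O)cc(O)c3c2=O)ccc1O | intermediate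
9 | methacrolein | C=C(C)C=O | starting material
10 | (E)-4-[5-(5,7-dihydroxy-4-oxochromen-3-yl)-2-hydroxyphenyl]-2-methylbut-2-enal | C/C(=C\Cc1cc(-c2coc3cc(O)cc(O)c3c2=O)ccc1O)C=O | intermediate
11 | Vogelin E | C/C(=C\Cc1cc(-c2coc3cc(O)cc(O)c3c2=O)ccc1O)CO | target

**Total step count:** 6, with no protecting-group steps.
**Longest linear sequence:** 6. Compound 5 is itself sold commercially, so entering the route there leaves 4 steps.

**Three steps most likely to fail**
1. **Step 5 (metathesis on the free o-allylphenol triphenol).**
   - Risks: allyl-to-propenyl isomerisation, catalyst sequestration by the phenols, and oxa-Michael closure of 10 to a dihydrobenzofuran.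
   - Fallback: abandon metathesis. Peracetylate 8 and cleave the allyl C=C (OsO4/NaIO4) to the arylacetaldehyde. Form the alkene by an E-selective stabilised Wittig reaction with 2-(triphenylphosphoranylidene)propanal. Then carry out the Luche reduction and K2CO3/MeOH deacetylation.
2. **Step 3 (4′-O versus 7-O selectivity).**
   - Risks: 7-O-allyl and 4′,7-di-O-allyl by-products. The 7-O isomer can be removed by extracting 7 into aqueous carbonate, because only 7 keeps the acidic 7-OH.
   - Fallback: remove the selectivity question entirely by installing the ether before the core exists. O-Allylate 4-hydroxyphenylacetonitrile, run a Houben–Hoesch acylation of phloroglucinol (ZnCl2/HCl, Et2O, 0 °C; then hydrolysis), and close ring C with the C1 reagent to reach 7.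
3. **Step 4 (Claisen above 200 °C on a polar, sparingly soluble triphenol).**
   - Risks: incomplete conversion, and cyclisation to the 2-methyldihydrobenzofuran.
   - Fallback: replace the pericyclic step with cross-coupling. Run Steps 1–2 with 3-iodo-4-hydroxyphenylacetic acid to give 3′-iodogenistein, then apply a neutral Stille allylation (allyltributylstannane, Pd(PPh3)4, DMF, 90 °C) to reach 8.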